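(The data were generated by integration with constants of no real substance, noise included.)

I have to decide whether this new flask is worth leaving on stirring for the full 10 d, so I reckon what stands in it then.

| setting | red | flask |
|---|---|---|
| left-handed substrate | 0.018 M | 0.018 M |
| right-handed substrate | 0.018 M | 0.018 M |
| coupling partner | 3 equiv | 3.00 equiv |
| free catalyst | 0.3 mol% | 0.2 mol% |
| remark | run made earlier |  |
| time |  | 10 d |

red run (percent of the left-handed substrate and right-handed substrate together charged)

| time / d | right-handed substrate / % | left-handed substrate / % |
|---|---|---|
| 0.167 | 49.6 | 42.2 |
| 0.500 | 50.7 | 31.6 |
| 0.833 | 50.4 | 23.9 |
| 1.25 | 48.9 | 19.2 |
| 1.67 | 49.1 | 12.4 |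
| 2.50 | 49.2 | 8.6 |
| 3.00 | 46.9 | 5.8 |

(scatter of a reading: 1 percentage point)

- free catalyst is single-handed; left-handed substrate and right-handed substrate are mirror images of each other, charged as a racemate, each of them at the stated concentration
- steps that have been proposed: coupling partner + free catalyst + left-handed substrate -> free catalyst + left-handed product; coupling partner + free catalyst + right-handed substrate -> free catalyst + right-handed product; coupling partner <-> dormant form; free catalyst -> spent catalyst
- no earlier run changes the charge of free catalyst; that part of a forecast is a guess

1. whether the excess of right-handed substrate over left-handed substrate among what is left of the two reaches 80% by 10 d (no / yes)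
2. the highest excess of right-handed substrate over left-handed substrate among what is left of the two up to 10 d

The bench rule for a partner in excess is pseudo-first-order: take one rate constant and count it down. The first reading of the red run gives the left-handed substrate an apparent constant of 1.02 d⁻¹, as a reading with its scatter. I guess that rate follows catalyst, which makes it 0.677 d⁻¹ in the new flask, and I take the catalyst as lasting. My first answer is then a left-handed fraction of 0.00115 of its own charge.

Putting that answer back shows the border of the rule. Counting coupling with the left-handed substrate and nothing else, using up that substrate costs a third of the partner's charge, which is no flood. So on my second round I assume rate follows partner and multiply throughout by 0.667, the partner fraction this reckoning leaves at the end.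

I call the result the exposure, the early constant times the catalyst ratio times the partner factor times the time: 4.51. The left-handed fraction of its own charge is exp(−exposure), in the new flask 0.0110. On the red run the same rule gives 0.131 at the last reading, which shows 0.116.

That last reading of the red run also gives a selectivity factor of 33.7, a poor reading, which in the new flask leaves a right-handed fraction of 0.874 by my reckoning. My excess at 10 d is then 97.5%, above the 80% asked, and it barely feels that poor factor, because the left-handed fraction is far smaller than the right-handed one.

The forecast says yes, with a top of 88%, between 79% and 97%: “I expect it to pass 80%, though not by a wide margin.” My figure lies above that range.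

The flask gives yes, with a top of 97.6%.

    coupling partner + free catalyst + left-handed substrate → free catalyst + left-handed product (k = 333 M⁻² min⁻¹)
    coupling partner + free catalyst + right-handed substrate → free catalyst + right-handed product (k = 3.10 M⁻² min⁻¹)
    coupling partner ⇌ dormant form (K = 0.502, k = 0.0196 min⁻¹)
    free catalyst → spent catalyst (k = 1.27 × 10⁻⁶ min⁻¹)

At 1.21 d the left-handed substrate has a half-life by its own coupling step of 1.3 d in this flask, short against the 10 d allowed, while the right-handed substrate has one by its own coupling step of 140 d, long against it. The exposure of 4.51 stands for a left-handed fraction of 0.0110, and at 10.0 d the flask holds 1.2% of the left-handed charge beside 96% of the right-handed charge.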